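## Analysis of the target

Penicanesin D (19) is made of two six-membered rings joined by one methylene group, with no fused or bridged ring system. Ring A is a pentasubstituted benzene: C1 carries the bridge CH2, C2 an acetyl group, C3 and C4 free hydroxyls, C5 a methoxy group, and C6 is the only CH. Ring B is a 4-hydroxy-2H-pyran-2-one with the bridge at C3 and a (2S)-2-hydroxypropyl chain at C6. The carbinol carbon of that chain is the only stereocentre; it is isolated from both rings, so there is no relative stereochemistry to control, only one absolute configuration to bring in and keep. Sensitive sites are the catechol (oxidation), the acidic 4-hydroxypyrone (ring opening by strong nucleophiles), the carbinol β to the pyrone (dehydration to a conjugated propenylpyrone) and the enolisable aryl methyl ketone, which interferes with any strong-base chemistry. The difficulties are the contiguous substitution of ring A, with three differentiated oxygens and the acetyl group wedged between the bridge and a hydroxyl, and the union of the two halves at a bare CH2 without O-alkylation of the pyrone. The route rests on ring B: C2–C3–C4 with the arylmethyl branch is a monosubstituted malonyl unit, and C5–C6–O1 with the carbinol chain is the enol of a methyl ketone. Ring B can therefore be assembled from those two pieces in the same operation that joins the aryl half to the chiral half.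

## Retrosynthetic reasoning

Target 19 is traced back to the ketal 18 and then to the silyl ether 17. The catechol is masked as an isopropylidene ketal and the carbinol as a tert-butyldiphenylsilyl ether. Both groups must survive the mineral acid that the ring closure sets free, and both come off without touching the methyl ether or the pyrone. The silyl group is removed first, so that the free catechol never meets basic fluoride.

In 17 the C4–C5 bond and the O1–C2 lactone bond of ring B are cut. This gives the arylmethylmalonyl dichloride 9 and the enol silane 15. The cut is made here because it removes the heterocycle and the inter-fragment link at once. The bridge CH2 is already part of the malonyl piece, so no C-alkylation of a preformed pyrone is needed, and the reaction runs without base, which protects the aryl ketone and the β-silyloxy ketone. The forward reaction must acylate the terminal carbon of 15 before its oxygen and then close the lactone.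

Dichloride 9 is the doubly activated form of malonic acid 8, which comes from diester 7 by saponification. The diester is carried as long as possible because it tolerates Lewis acids and acid catalysis, whereas the free malonic acid decarboxylates.

Ketal 7 goes back to catechol 6, and 6 to the trimethoxy ketone 4. Acetylating an unsymmetrical catechol precursor would leave two ring positions in competition, one ortho to hydroxyl and one ortho to methoxyl, with no firm basis for choosing between them. In the trimethoxy series the two open ring positions are equivalent, so the acetyl position is fixed by symmetry. The ketone then picks out which two of the three methoxy groups are removed: the one beside it by chelation, and the next one through the cyclic borate 5. This costs one extra step but takes all regiochemical risk out of ring A.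

Ketone 4 comes from Friedel–Crafts acetylation of the symmetrical benzylmalonate 3, and 3 from alkylation of dimethyl malonate (2) with the benzylic chloride 1. The C–C bond between the bridge carbon and the future pyrone C3 is thus made in the first step by the simplest reaction available.

Enol silane 15 is the kinetic, methyl-side enol derivative of ketone 13, reached through the lithium enolate 14. Ketone 13 comes from Weinreb amide 12, this from silyl ether 11, and 11 from the hydroxy ester 10, which supplies the (S)-stereocentre. None of these steps makes or breaks a bond at that carbon.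

## Alternatives that were turned down

Alternative 1: Ring A is disconnected at two ring bonds: the bond between the benzyloxy-bearing and the methoxy-bearing carbon, and the bond between the acetyl-bearing and the chain-bearing carbon. In the forward direction TiCl4 would condense the bis(silyloxy)diene A2 with the dimethoxy enone A3 in a formal [3+3] reaction to give the arene A1.
- For: every substituent of ring A is placed by construction, and the three oxygens emerge already differentiated (free hydroxyl beside the acetyl, benzyl ether, methyl ether). On this point it is stronger than the chosen route, which needs an acylation and a directed demethylation.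
- Against: A1 is a propanoate. Ring B and the chiral chain are still missing and would have to be built by ester enolate chemistry next to a free phenol and an enolisable aryl ketone.
- Against: A2 must be made regio- and geometrically defined from an unsymmetrical diketone carrying an α-benzyloxy group, and TiCl4 threatens the benzyl ether.
- Comparison: the key step would build a benzene ring, which can be bought with its oxygens in place, and leave the harder ring for linear work. The chosen strategy buys the benzene, spends two ordinary steps on its substitution, and uses its key step to make ring B and join the fragments.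

Alternative 2: Ring A is disconnected between the unsubstituted CH and the bridge-bearing carbon, and between the acetyl-bearing carbon and the neighbouring phenol carbon. The silyl ketene acetal diene A5 would add to the ynone A6 in a Diels–Alder reaction, and the adduct would aromatise by losing one methoxy group as the alcohol to give A4.
- For: the polarity match of the nucleophilic CH2 terminus of A5 with the β-carbon of A6 fixes the regiochemistry. A4 already carries the malonate and is a benzyl-protected relative of 6, so it would feed the same pyrone-forming condensation. It also avoids the chelation-controlled demethylation and offers a benzyl ether removable by hydrogenolysis, which is an advantage.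
- Against: A5 is a tetra-oxygenated double enol ether that is laborious to make and sensitive to hydrolysis. A6 is an internal ynone with an acidic propargylic malonate CH (risk of allene isomerisation) and should need heat that A5 would not tolerate.
- Comparison: this is a longer and more fragile way to a compound equivalent to 6, which the chosen route should reach in three steps from commercial materials by classical, scalable reactions whose regiochemistry is fixed by symmetry.

Alternative 3: Only the O1–C6 bond of ring B is disconnected, back to the acetylenic β-keto ester A8. Ph3PAuNTf2 (monovalent gold) would activate the triple bond, the tert-butyl ester carbonyl oxygen would add 6-endo-dig to the alkyne carbon remote from the ketone, and loss of the tert-butyl group as the alkene would give pyrone A7.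
- For: the ring closure is neutral and very mild, produces no mineral acid, allows the smaller silyl group on the carbinol, and its regiochemistry is dictated by the polarisation of the ynone. As a single operation it is more predictable than the key step chosen here.
- Against: it forms one bond and joins nothing. The difficulty moves into A8, whose C3–C4 bond needs acylation or aldol chemistry of a tert-butyl 3-arylpropanoate enolate. That is strong-base chemistry on a substrate with an enolisable aryl methyl ketone, so the acetyl group would have to be masked and unmasked.
- Comparison: the chosen strategy offers convergence instead. Both ring bonds are formed in the step that unites the two halves, no base meets the aryl ketone, and the linear sequence is shorter.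

Key step: step 11

## Route

Remark on the chemistry: compounds 1, 2 and 10 are taken as purchased, 10 in high enantiomeric purity. The dichloride 9 and the enol silane 15 are used crude, directly after evaporation or filtration.

Step 1
Reactants: 1 5-(chloromethyl)-1,2,3-trimethoxybenzene (3,4,5-trimethoxybenzyl chloride); 2 dimethyl malonate
Product: 3 dimethyl 2-[(3,4,5-trimethoxyphenyl)methyl]propanedioate
Conditions: 2 (3 equiv), NaH (1.1 equiv), THF/DMF, 0 °C → rt; excess 2 removed by distillation
Reagents that add atoms: none
Why: Malonic ester alkylation (SN2) of a reactive benzylic chloride by sodium dimethyl malonate; the excess of 2 suppresses a second benzylation.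

Step 2
Reactants: 3 dimethyl 2-[(3,4,5-trimethoxyphenyl)methyl]propanedioate
Product: 4 dimethyl 2-[(2-acetyl-3,4,5-trimethoxyphenyl)methyl]propanedioate
Conditions: AcCl (1.5 equiv), SnCl4 (3 equiv), CH2Cl2, 0 °C → rt
Reagents that add atoms: acetyl chloride, CC(=O)Cl
Why: Friedel–Crafts acylation of an electron-rich arene; the two free ring positions of 3 are equivalent by symmetry, so only one monoacetyl product is possible, and the new ketone deactivates the ring against a second acylation.

Step 3
Reactants: 4 dimethyl 2-[(2-acetyl-3,4,5-trimethoxyphenyl)methyl]propanedioate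
Product: 6 dimethyl 2-[(2-acetyl-3,4-dihydroxy-5-methoxyphenyl)methyl]propanedioate, via cyclic chloroborate 5 (not isolated)
Conditions: BCl3 (3 equiv, 1 M in CH2Cl2), CH2Cl2, −20 °C → rt; then H2O
Reagents that add atoms: none
Why: Carbonyl-directed Lewis-acid ether cleavage: BCl3 bound to the ketone oxygen should cleave the methoxy group beside it, and the aryloxyboron chloride formed should cleave the next methoxy group by closing the five-membered dioxaborole 5, which leaves the third methoxy group untouched; water then hydrolyses 5 to the catechol.

Step 4
Reactants: 6 dimethyl 2-[(2-acetyl-3,4-dihydroxy-5-methoxyphenyl)methyl]propanedioate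
Product: 7 dimethyl 2-[(4-acetyl-7-methoxy-2,2-dimethyl-1,3-benzodioxol-5-yl)methyl]propanedioate
Conditions: Me2C(OMe)2 (5 equiv), TsOH·H2O (5 mol %), toluene, reflux, Soxhlet with 4 Å molecular sieves
Reagents that add atoms: 2,2-dimethoxypropane, COC(C)(C)OC
Why: Acid-catalysed ketal exchange to the five-membered 2,2-dimethyl-1,3-benzodioxole, driven by removal of methanol, which should also overcome the hydrogen bond of the hydroxyl next to the acetyl group; any ketal formed at the hindered aryl ketone reverts on aqueous work-up.

Step 5
Reactants: 7 dimethyl 2-[(4-acetyl-7-methoxy-2,2-dimethyl-1,3-benzodioxol-5-yl)methyl]propanedioate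
Product: 8 2-[(4-acetyl-7-methoxy-2,2-dimethyl-1,3-benzodioxol-5-yl)methyl]propanedioic acid
Conditions: LiOH·H2O (4 equiv), THF/MeOH/H2O, 0 °C → rt; then 1 M HCl, 0 °C, to pH 2–3; extraction and evaporation below 30 °C
Reagents that add atoms: lithium hydroxide, [Li+].[OH-]
Why: Saponification of both methyl esters at or below room temperature; the doubly ortho-substituted aryl ketone is a poor electrophile, so reversible aldol addition of the malonate anion should not compete, and cold, brief acidification frees the diacid without decarboxylation or loss of the ketal.

Step 6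
Reactants: 8 2-[(4-acetyl-7-methoxy-2,2-dimethyl-1,3-benzodioxol-5-yl)methyl]propanedioic acid
Product: 9 2-[(4-acetyl-7-methoxy-2,2-dimethyl-1,3-benzodioxol-5-yl)methyl]propanedioyl dichloride
Conditions: (COCl)2 (2.5 equiv), DMF (cat.), CH2Cl2, 0 °C → rt; evaporated at rt, used at once
Reagents that add atoms: oxalyl chloride, ClC(=O)C(=O)Cl
Why: Acid chloride formation through the chloroiminium (Vilsmeier-type) catalyst; all by-products are gases, so the dichloride should be obtained by evaporation without heating, which avoids ketene formation and decarboxylation.

Step 7
Reactants: 10 ethyl (S)-3-hydroxybutanoate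
Product: 11 ethyl (S)-3-[(tert-butyldiphenylsilyl)oxy]butanoate
Conditions: TBDPSCl (1.1 equiv), imidazole (2.2 equiv), DMF, rt
Reagents that add atoms: tert-butyl(chloro)diphenylsilane, CC(C)(C)[Si](Cl)(c1ccccc1)c1ccccc1
Why: Imidazole-promoted O-silylation of a secondary alcohol; the stereocentre is not involved, and this silyl group is chosen because it withstands anhydrous HCl in the key step.

Step 8
Reactants: 11 ethyl (S)-3-[(tert-butyldiphenylsilyl)oxy]butanoate
Product: 12 (S)-3-[(tert-butyldiphenylsilyl)oxy]-N-methoxy-N-methylbutanamide
Conditions: MeNH(OMe)·HCl (1.6 equiv), i-PrMgCl (3.2 equiv), THF, −20 °C → 0 °C; aq. NH4Cl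
Reagents that add atoms: N,O-dimethylhydroxylamine hydrochloride, CNOC.Cl
Why: Weinreb amide formation by aminolysis of the ester with the chloromagnesium amide generated in the flask; at −20 °C this amide is nucleophilic but should not trigger β-elimination of the silyloxy group.

Step 9
Reactants: 12 (S)-3-[(tert-butyldiphenylsilyl)oxy]-N-methoxy-N-methylbutanamide
Product: 13 (S)-4-[(tert-butyldiphenylsilyl)oxy]pentan-2-one
Conditions: MeMgBr (1.5 equiv), THF, 0 °C; aq. NH4Cl
Reagents that add atoms: methylmagnesium bromide, C[Mg]Br
Why: Weinreb ketone synthesis; the chelated tetrahedral adduct resists a second addition and collapses to the methyl ketone only on work-up.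

Step 10
Reactants: 13 (S)-4-[(tert-butyldiphenylsilyl)oxy]pentan-2-one
Product: 15 (S)-tert-butyldiphenyl{[4-(trimethylsilyloxy)pent-4-en-2-yl]oxy}silane, via lithium enolate 14 (not isolated)
Conditions: LDA (1.1 equiv), THF, −78 °C; Me3SiCl (1.3 equiv), −78 °C → 0 °C; pentane, filtration, evaporation
Reagents that add atoms: chlorotrimethylsilane, C[Si](C)(C)Cl
Why: Kinetic enolisation: LDA at −78 °C should remove a proton from the unhindered methyl group and not from the CH2 shielded by the bulky silyloxy group, and the lithium enolate 14 is trapped on oxygen by Me3SiCl; non-aqueous isolation protects the labile enol silane.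

Step 11
Reactants: 9 2-[(4-acetyl-7-methoxy-2,2-dimethyl-1,3-benzodioxol-5-yl)methyl]propanedioyl dichloride; 15 (S)-tert-butyldiphenyl{[4-(trimethylsilyloxy)pent-4-en-2-yl]oxy}silane
Product: 17 3-[(4-acetyl-7-methoxy-2,2-dimethyl-1,3-benzodioxol-5-yl)methyl]-6-[(2S)-2-(tert-butyldiphenylsilyloxy)propyl]-4-hydroxy-2H-pyran-2-one, via dioxooctanoyl chloride 16 (not isolated)
Conditions: 15 (1.3 equiv), CH2Cl2, −78 °C → rt, no base, argon sweep; aqueous work-up
Reagents that add atoms: none
Why: The terminal carbon of enol silane 15 attacks one acyl chloride of 9 and Me3SiCl leaves, which forms the pyrone C4–C5 bond and gives the 3,5-dioxo acyl chloride 16; this is the known base-free condensation of malonyl dichlorides with silyl enol ethers to 4-hydroxy-2-pyrones, the closest reaction type. In 16 the ketone derived from 15 enolises towards the central CH2, and its enol oxygen attacks the remaining acyl chloride carbon in a 6-exo-trig acylation that forms the O1–C2 lactone bond and closes ring B; loss of HCl and tautomerisation at C3 give the hydroxypyrone, the thermodynamic sink. No stereocentre is created: the malonyl CH becomes the sp2 carbon C3, and the (S)-carbinol carbon lies two atoms from any reacting centre and has no base present to cause elimination or epimerisation. The step needs regioselectivity, in that ring carbon C5 must come from the CH2= terminus and not from the chain CH2, and this is fixed beforehand by the position of the double bond in 15. It needs C-acylation before O-acylation, which a neutral silyl enol ether favours where a metal enolate would not. It needs chemoselectivity against the aryl methyl ketone of 9, which carries no silyl activation, is flanked by two ortho substituents and should enolise far more slowly than 15 reacts. The HCl set free should be tolerated by the tert-butyldiphenylsilyl ether and, without water, by the ketal, and the small excess of 15 covers any protodesilylation.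

Step 12
Reactants: 17 3-[(4-acetyl-7-methoxy-2,2-dimethyl-1,3-benzodioxol-5-yl)methyl]-6-[(2S)-2-(tert-butyldiphenylsilyloxy)propyl]-4-hydroxy-2H-pyran-2-one
Product: 18 3-[(4-acetyl-7-methoxy-2,2-dimethyl-1,3-benzodioxol-5-yl)methyl]-4-hydroxy-6-[(2S)-2-hydroxypropyl]-2H-pyran-2-one
Conditions: TBAF (3 equiv), AcOH (3 equiv), THF, rt → 40 °C
Reagents that add atoms: none
Why: Fluoride-induced cleavage of the Si–O bond, driven by the strength of the Si–F bond; acetic acid buffers the medium so that the pyrone meets no strong base, and the C–O bond of the stereocentre is not touched.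

Step 13
Reactants: 18 3-[(4-acetyl-7-methoxy-2,2-dimethyl-1,3-benzodioxol-5-yl)methyl]-4-hydroxy-6-[(2S)-2-hydroxypropyl]-2H-pyran-2-one
Product: 19 3-[(2-acetyl-3,4-dihydroxy-5-methoxyphenyl)methyl]-4-hydroxy-6-[(2S)-2-hydroxypropyl]-2H-pyran-2-one (penicanesin D)
Conditions: TFA/H2O (9:1), 0 °C → rt, argon; evaporation, MeOH chase
Reagents that add atoms: none
Why: Acid hydrolysis of the catechol isopropylidene ketal through its oxocarbenium ion; the aryl methyl ether, the pyrone and the carbinol should be unaffected at room temperature, and the methanol chase cleaves any trifluoroacetate formed at the secondary alcohol.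

## Compound list

1 | 5-(chloromethyl)-1,2,3-trimethoxybenzene (3,4,5-trimethoxybenzyl chloride) | COc1cc(CCl)cc(OC)c1OC | starting material
2 | dimethyl malonate | COC(=O)CC(=O)OC | starting material
3 | dimethyl 2-[(3,4,5-trimethoxyphenyl)methyl]propanedioate | COC(=O)C(Cc1cc(OC)c(OC)c(OC)c1)C(=O)OC | intermediate
4 | dimethyl 2-[(2-acetyl-3,4,5-trimethoxyphenyl)methyl]propanedioate | COC(=O)C(Cc1cc(OC)c(OC)c(OC)c1C(C)=O)C(=O)OC | intermediate
5 | dimethyl 2-[(4-acetyl-2-chloro-7-methoxy-1,3,2-benzodioxaborol-5-yl)methyl]propanedioate | COC(=O)C(Cc1cc(OC)c2OB(Cl)Oc2c1C(C)=O)C(=O)OC | intermediate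
6 | dimethyl 2-[(2-acetyl-3,4-dihydroxy-5-methoxyphenyl)methyl]propanedioate | COC(=O)C(Cc1cc(OC)c(O)c(O)c1C(C)=O)C(=O)OC | intermediate
7 | dimethyl 2-[(4-acetyl-7-methoxy-2,2-dimethyl-1,3-benzodioxol-5-yl)methyl]propanedioate | COC(=O)C(Cc1cc(OC)c2OC(C)(C)Oc2c1C(C)=O)C(=O)OC | intermediate
8 | 2-[(4-acetyl-7-methoxy-2,2-dimethyl-1,3-benzodioxol-5-yl)methyl]propanedioic acid | COc1cc(CC(C(O)=O)C(O)=O)c(C(C)=O)c2OC(C)(C)Oc12 | intermediate
9 | 2-[(4-acetyl-7-methoxy-2,2-dimethyl-1,3-benzodioxol-5-yl)methyl]propanedioyl dichloride | COc1cc(CC(C(Cl)=O)C(Cl)=O)c(C(C)=O)c2OC(C)(C)Oc12 | intermediate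
10 | ethyl (S)-3-hydroxybutanoate | CCOC(=O)C[C@H](C)O | starting material
11 | ethyl (S)-3-[(tert-butyldiphenylsilyl)oxy]butanoate | CCOC(=O)C[C@H](C)O[Si](c1ccccc1)(c1ccccc1)C(C)(C)C | intermediate
12 | (S)-3-[(tert-butyldiphenylsilyl)oxy]-N-methoxy-N-methylbutanamide | CON(C)C(=O)C[C@H](C)O[Si](c1ccccc1)(c1ccccc1)C(C)(C)C | intermediate
13 | (S)-4-[(tert-butyldiphenylsilyl)oxy]pentan-2-one | CC(=O)C[C@H](C)O[Si](c1ccccc1)(c1ccccc1)C(C)(C)C | intermediate
14 | lithium (S)-4-[(tert-butyldiphenylsilyl)oxy]pent-1-en-2-olate | [Li+].C=C([O-])C[C@H](C)O[Si](c1ccccc1)(c1ccccc1)C(C)(C)C | intermediate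
15 | (S)-tert-butyldiphenyl{[4-(trimethylsilyloxy)pent-4-en-2-yl]oxy}silane | C=C(O[Si](C)(C)C)C[C@H](C)O[Si](c1ccccc1)(c1ccccc1)C(C)(C)C | intermediate
16 | (7S)-2-[(4-acetyl-7-methoxy-2,2-dimethyl-1,3-benzodioxol-5-yl)methyl]-7-[(tert-butyldiphenylsilyl)oxy]-3,5-dioxooctanoyl chloride (mixture at C2) | COc1cc(CC(C(Cl)=O)C(=O)CC(=O)C[C@H](C)O[Si](c2ccccc2)(c2ccccc2)C(C)(C)C)c(C(C)=O)c2OC(C)(C)Oc12 | intermediate
17 | 3-[(4-acetyl-7-methoxy-2,2-dimethyl-1,3-benzodioxol-5-yl)methyl]-6-[(2S)-2-(tert-butyldiphenylsilyloxy)propyl]-4-hydroxy-2H-pyran-2-one | COc1cc(Cc2c(O)cc(C[C@H](C)O[Si](c3ccccc3)(c3ccccc3)C(C)(C)C)oc2=O)c(C(C)=O)c2OC(C)(C)Oc12 | intermediate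
18 | 3-[(4-acetyl-7-methoxy-2,2-dimethyl-1,3-benzodioxol-5-yl)methyl]-4-hydroxy-6-[(2S)-2-hydroxypropyl]-2H-pyran-2-one | COc1cc(Cc2c(O)cc(C[C@H](C)O)oc2=O)c(C(C)=O)c2OC(C)(C)Oc12 | intermediate
19 | 3-[(2-acetyl-3,4-dihydroxy-5-methoxyphenyl)methyl]-4-hydroxy-6-[(2S)-2-hydroxypropyl]-2H-pyran-2-one (penicanesin D) | COc1cc(Cc2c(O)cc(C[C@H](C)O)oc2=O)c(C(C)=O)c(O)c1O | target

## Step count and risks

Total step count: 13. Longest linear sequence: 9 steps (from 1 through steps 1–6 and 11–13); the chiral branch from 10 is 7 steps (steps 7–13).

Step 11 (key step). The most likely failure is loss of the nucleophile: the HCl released in the ring closure may protodesilylate 15 before it has been acylated. The second is loss of the electrophile: the crude, doubly activated 9 may shed HCl to a chlorocarbonyl ketene and oligomerise, or the enol of its own aryl methyl ketone may be acylated. The fallback forms the same two ring bonds in two separate events and sets out from diester 7 and enol silane 15. One ester of 7 is hydrolysed with one equivalent of KOH in MeOH to the malonic half-ester F1. Oxalyl chloride converts it into the mono acid chloride F2, which has only one acylating site and cannot oligomerise. F2 C-acylates 15 (CH2Cl2, −78 °C → rt, ZnCl2 catalyst if needed) to give the 3,5-dioxo ester F3. DBU in toluene at 60–80 °C then deprotonates only the 1,3-diketone and closes the lactone onto the methyl ester. The route is rejoined at 17.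

Step 4. Ketalisation may stall, because the hydroxyl next to the acetyl group is held in a hydrogen bond and the catechol is electron-poor, and prolonged acid and heat may cause self-condensation of the keto malonate. The same ketal must also be hydrolysed beside a dehydration-prone carbinol in step 13. The fallback gives up the ketal and carries the methyl ethers through the pyrone synthesis; it sets out from 4.
- LiOH saponification gives the trimethoxy malonic acid F4, and oxalyl chloride gives the trimethoxy dichloride F5.
- Condensation with 15 as in step 11 gives the trimethoxy pyrone silyl ether F6.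
- BCl3 in CH2Cl2 (−78 °C → rt) then removes the two methoxy groups next to the acetyl group with the selectivity of step 3, while the carbinol is still silylated, to give the catechol silyl ether F7.
- TBAF/AcOH returns to the route at 19.

This path is two steps shorter, but it places the Lewis-acid demethylation on the complete skeleton, which is why it is held in reserve.

Step 6. The malonic acid may lose CO2 during activation, and the HCl formed may attack the ketal or leave half-converted material that forms anhydride oligomers. The fallback avoids free acid and HCl and sets out from 8. N,O-Bis(trimethylsilyl)acetamide in CH2Cl2 gives the bis(trimethylsilyl) malonate F8. Oxalyl chloride with catalytic DMF then exchanges each silyl ester for the acid chloride, releasing only Me3SiCl, CO and CO2. The route is rejoined at 9.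

Step 2. Acylation at a position flanked by two substituents may be slow while the malonate ties up the Lewis acid, and forcing it may bring premature ether or ester cleavage. The fallback replaces electrophilic acylation by halogenation and cross-coupling and sets out from 3. NBS in MeCN gives the aryl bromide F9; symmetry again allows only one monobromide. Stille coupling with tributyl(1-ethoxyvinyl)stannane under Pd(PPh3)4 (zerovalent palladium) in toluene at 100 °C gives the enol ether F10. Dilute HCl in THF hydrolyses it, and the route is rejoined at 4.

Step 10. Some deprotonation may occur at the internal CH2, which leads to the wrong enol silane and to elimination of the silyloxy group, and the trimethylsilyl enol ether may hydrolyse during isolation. The fallback fixes the position of the double bond by construction and sets out from Weinreb amide 12. (Trimethylsilyl)methyllithium in THF (−78 °C → 0 °C, neutral work-up) gives the α-silyl ketone F11. Its thermal 1,3-shift of silicon from carbon to oxygen (Brook-type rearrangement, toluene, sealed tube) can only give the terminal enol silane, and the route is rejoined at 15.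

## Further compounds

F1 | step 11 | 2-[(4-acetyl-7-methoxy-2,2-dimethyl-1,3-benzodioxol-5-yl)methyl]-3-methoxy-3-oxopropanoic acid (racemic) | COC(=O)C(Cc1cc(OC)c2OC(C)(C)Oc2c1C(C)=O)C(O)=O
F2 | step 11 | methyl 2-[(4-acetyl-7-methoxy-2,2-dimethyl-1,3-benzodioxol-5-yl)methyl]-3-chloro-3-oxopropanoate (racemic) | COC(=O)C(Cc1cc(OC)c2OC(C)(C)Oc2c1C(C)=O)C(Cl)=O
F3 | step 11 | methyl (7S)-2-[(4-acetyl-7-methoxy-2,2-dimethyl-1,3-benzodioxol-5-yl)methyl]-7-[(tert-butyldiphenylsilyl)oxy]-3,5-dioxooctanoate (mixture at C2) | COC(=O)C(Cc1cc(OC)c2OC(C)(C)Oc2c1C(C)=O)C(=O)CC(=O)C[C@H](C)O[Si](c1ccccc1)(c1ccccc1)C(C)(C)C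
F4 | step 4 | 2-[(2-acetyl-3,4,5-trimethoxyphenyl)methyl]propanedioic acid | COc1cc(CC(C(O)=O)C(O)=O)c(C(C)=O)c(OC)c1OC
F5 | step 4 | 2-[(2-acetyl-3,4,5-trimethoxyphenyl)methyl]propanedioyl dichloride | COc1cc(CC(C(Cl)=O)C(Cl)=O)c(C(C)=O)c(OC)c1OC
F6 | step 4 | 3-[(2-acetyl-3,4,5-trimethoxyphenyl)methyl]-6-[(2S)-2-(tert-butyldiphenylsilyloxy)propyl]-4-hydroxy-2H-pyran-2-one | COc1cc(Cc2c(O)cc(C[C@H](C)O[Si](c3ccccc3)(c3ccccc3)C(C)(C)C)oc2=O)c(C(C)=O)c(OC)c1OC
F7 | step 4 | 3-[(2-acetyl-3,4-dihydroxy-5-methoxyphenyl)methyl]-6-[(2S)-2-(tert-butyldiphenylsilyloxy)propyl]-4-hydroxy-2H-pyran-2-one | COc1cc(Cc2c(O)cc(C[C@H](C)O[Si](c3ccccc3)(c3ccccc3)C(C)(C)C)oc2=O)c(C(C)=O)c(O)c1O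
F8 | step 6 | bis(trimethylsilyl) 2-[(4-acetyl-7-methoxy-2,2-dimethyl-1,3-benzodioxol-5-yl)methyl]propanedioate | COc1cc(CC(C(=O)O[Si](C)(C)C)C(=O)O[Si](C)(C)C)c(C(C)=O)c2OC(C)(C)Oc12
F9 | step 2 | dimethyl 2-[(2-bromo-3,4,5-trimethoxyphenyl)methyl]propanedioate | COC(=O)C(Cc1cc(OC)c(OC)c(OC)c1Br)C(=O)OC
F10 | step 2 | dimethyl 2-{[2-(1-ethoxyethenyl)-3,4,5-trimethoxyphenyl]methyl}propanedioate | CCOC(=C)c1c(OC)c(OC)c(OC)cc1CC(C(=O)OC)C(=O)OC
F11 | step 10 | (4S)-4-[(tert-butyldiphenylsilyl)oxy]-1-(trimethylsilyl)pentan-2-one | C[Si](C)(C)CC(=O)C[C@H](C)O[Si](c1ccccc1)(c1ccccc1)C(C)(C)C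
A1 | alternative 1 | methyl 3-[2-acetyl-4-(benzyloxy)-3-hydroxy-5-methoxyphenyl]propanoate | COc1cc(CCC(=O)OC)c(C(C)=O)c(O)c1OCc1ccccc1
A2 | alternative 1 | 1-(benzyloxy)-2,4-bis(trimethylsilyloxy)penta-1,3-diene | CC(O[Si](C)(C)C)=CC(O[Si](C)(C)C)=COCc1ccccc1
A3 | alternative 1 | methyl 6,6-dimethoxy-4-oxohex-5-enoate | COC(=O)CCC(=O)C=C(OC)OC
A4 | alternative 2 | dimethyl 2-{[2-acetyl-4-(benzyloxy)-3-hydroxy-5-methoxyphenyl]methyl}propanedioate | COc1cc(CC(C(=O)OC)C(=O)OC)c(C(C)=O)c(O)c1OCc1ccccc1
A5 | alternative 2 | {[2-(benzyloxy)-1,3-dimethoxybuta-1,3-dien-1-yl]oxy}trimethylsilane | C=C(OC)C(OCc1ccccc1)=C(OC)O[Si](C)(C)C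
A6 | alternative 2 | dimethyl 2-(4-oxopent-2-yn-1-yl)propanedioate | CC(=O)C#CCC(C(=O)OC)C(=O)OC
A7 | alternative 3 | 3-[(4-acetyl-7-methoxy-2,2-dimethyl-1,3-benzodioxol-5-yl)methyl]-6-[(2S)-2-(tert-butyldimethylsilyloxy)propyl]-4-hydroxy-2H-pyran-2-one | COc1cc(Cc2c(O)cc(C[C@H](C)O[Si](C)(C)C(C)(C)C)oc2=O)c(C(C)=O)c2OC(C)(C)Oc12
A8 | alternative 3 | tert-butyl (7S)-2-[(4-acetyl-7-methoxy-2,2-dimethyl-1,3-benzodioxol-5-yl)methyl]-7-[(tert-butyldimethylsilyl)oxy]-3-oxooct-4-ynoate (mixture at C2) | COc1cc(CC(C(=O)OC(C)(C)C)C(=O)C#CC[C@H](C)O[Si](C)(C)C(C)(C)C)c(C(C)=O)c2OC(C)(C)Oc12
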